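The route rests on opening the lactone ring (O1–C2–C3–C4–C4a–C8a) at C2–C3 and C2–O1. C2 is a lone carbonyl carbon between C3 and O1, and C4 is a methine that carries phenyl and the aryl carbon C4a, so the ring maps onto carbon monoxide and a 2-(1-phenylvinyl)phenol. One palladium-hydride cyclocarbonylation forms both bonds, closes the ring and sets C4 as R. Its substrate is the achiral 2,6-dihydroxy-4-(methoxymethoxy)-3-(1-phenylvinyl)benzophenone, in which the acetal caps the second oxygen beside the alkene and thereby fixes the lactone regiochemistry. The C6 prenyl group is installed last by Claisen rearrangement of a 1,1-dimethylallyl ether.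

Key step: step 4

Assumption: the sense of induction of the chiral bisphosphine on this substrate cannot be predicted, so the ligand antipode is assigned in a test run; the route is written for the antipode that gives (R) at C4.

Step 1
Reactants: 1 2,4,6-trihydroxybenzophenone
Product: 2 (2,6-dihydroxy-4-(methoxymethoxy)phenyl)(phenyl)methanone
Conditions: MOMCl (1.05 equiv), i-Pr2NEt (1.2 equiv), CH2Cl2, 0 °C
Reagents that add atoms: chloromethyl methyl ether (MOMCl), COCCl
Why: Williamson-type O-alkylation (MOM ether formation); the 4-OH is para to the benzoyl group, the most acidic and the only one not hydrogen-bonded to the ketone, so one equivalent of MOMCl should cap it selectively.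

Step 2
Reactants: 2 (2,6-dihydroxy-4-(methoxymethoxy)phenyl)(phenyl)methanone
Product: 3 (2,6-dihydroxy-3-iodo-4-(methoxymethoxy)phenyl)(phenyl)methanone
Conditions: NIS (1.0 equiv), DMF, −20 to 0 °C
Reagents that add atoms: N-iodosuccinimide, O=C1CCC(=O)N1I
Why: Electrophilic aromatic iodination; the two ring CH positions of 2 are equivalent, so one equivalent of NIS at low temperature should give a single mono-iodide under acid-free conditions that leave the acetal intact.

Step 3
Reactants: 3 (2,6-dihydroxy-3-iodo-4-(methoxymethoxy)phenyl)(phenyl)methanone; 4 1-phenylvinylboronic acid pinacol ester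
Product: 5 (2,6-dihydroxy-4-(methoxymethoxy)-3-(1-phenylvinyl)phenyl)(phenyl)methanone
Conditions: Pd(OAc)2 (5 mol %), SPhos (10 mol %), K3PO4 (4 equiv), 1,4-dioxane/H2O 5:1, 80 °C
Reagents that add atoms: none
Why: Suzuki–Miyaura coupling; the aryl iodide should add oxidatively with ease, and a bulky biarylphosphine supports coupling at the doubly ortho-substituted carbon with the phenols present as phenoxides.

Step 4
Reactants: 5 (2,6-dihydroxy-4-(methoxymethoxy)-3-(1-phenylvinyl)phenyl)(phenyl)methanone; 6 carbon monoxide
Product: 7 (R)-8-benzoyl-7-hydroxy-5-(methoxymethoxy)-4-phenylchroman-2-one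
Conditions: Pd(OAc)2 (5 mol %), DTBM-SEGPHOS (6 mol %, antipode per the assumption), CO (30 bar), H2 (5 bar), toluene, 90 °C
Reagents that add atoms: none
Why: Pd(0) with the bisphosphine and H2/AcOH gives a chiral Pd–H that adds across the 1,1-diarylethene of 5 with H to the diaryl carbon (C4) and Pd to the CH2 carbon (C3); CO inserts to the acyl-palladium (C2–C3) and the neighbouring phenol oxygen displaces palladium at the acyl carbon (C2–O1), returning Pd–H. The closest known reaction type is the palladium-hydride cyclocarbonylation (intramolecular hydroesterification) of 2-(1-substituted vinyl)phenols to 4-substituted 3,4-dihydrocoumarins, including ligand-controlled asymmetric versions on 1,1-disubstituted alkenes. The lactone closes in a 6-exo-trig acyl substitution. C4 is set by the ligand, which selects the alkene face that receives hydride, and the CO pressure traps the primary alkyl before β-hydride elimination can reverse the insertion. The step needs anti-Markovnikov insertion, secured because the alternative tertiary diaryl alkyl-palladium is congested and cannot lead to a six-membered ring, and a single lactonisation mode, secured because the only other oxygen beside the alkene is MOM-capped and the sulfonic-acid-free conditions keep that acetal in place. No other alkene is present to compete for the hydride.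

Step 5
Reactants: 7 (R)-8-benzoyl-7-hydroxy-5-(methoxymethoxy)-4-phenylchroman-2-one
Product: 8 (R)-8-benzoyl-5,7-dihydroxy-4-phenylchroman-2-one
Conditions: ZnBr2 (1 equiv), n-PrSH (2 equiv), CH2Cl2, 0 °C to rt
Reagents that add atoms: none
Why: Lewis-acid-assisted acetal cleavage with thiol capture of the methoxymethyl cation; the aprotic, alcohol-free conditions should remove the MOM group without alcoholysis of the aryl lactone and keep the electrophile away from the electron-rich C6 position, and C4 is not involved.

Step 6
Reactants: 8 (R)-8-benzoyl-5,7-dihydroxy-4-phenylchroman-2-one; 9 3-chloro-3-methylbut-1-yne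
Product: 10 (R)-8-benzoyl-7-hydroxy-5-((2-methylbut-3-yn-2-yl)oxy)-4-phenylchroman-2-one
Conditions: 9 (1.2 equiv), DBU (1.3 equiv), CuCl2·2H2O (1 mol %), MeCN, 0 °C
Reagents that add atoms: none
Why: Copper-catalysed propargylic etherification of a phenol; the 5-OH is para to the benzoyl group, acidic and not chelated, whereas the 7-OH is hydrogen-bonded to the ketone, the non-nucleophilic base at 0 °C spares the lactone, and a minor 7-O ether would converge on the same C6 product later.

Step 7
Reactants: 10 (R)-8-benzoyl-7-hydroxy-5-((2-methylbut-3-yn-2-yl)oxy)-4-phenylchroman-2-one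
Product: 11 (R)-8-benzoyl-7-hydroxy-5-((2-methylbut-3-en-2-yl)oxy)-4-phenylchroman-2-one
Conditions: H2 (1 atm), Lindlar catalyst, quinoline, EtOAc, rt
Reagents that add atoms: none
Why: Lindlar semi-hydrogenation; the poisoned palladium catalyst should stop at the terminal alkene and leave the diaryl ketone, the lactone and the C4 stereocentre alone.

Step 8
Reactants: 11 (R)-8-benzoyl-7-hydroxy-5-((2-methylbut-3-en-2-yl)oxy)-4-phenylchroman-2-one
Product: 13 (R)-8-benzoyl-5,7-dihydroxy-6-(3-methylbut-2-en-1-yl)-4-phenylchroman-2-one, via C6-prenyl cyclohexadienone tautomer 12 (not isolated)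
Conditions: toluene, 110 °C, sealed tube, degassed
Reagents that add atoms: none
Why: Aromatic Claisen rearrangement; the [3,3] shift transfers the allyl unit with inversion to C6, the only open ortho position (C4a is substituted and the para carbon C8 is blocked), and tautomerisation of the dienone gives the prenyl phenol under neutral conditions that cannot cyclise it or affect C4.

Compound list
1 | 2,4,6-trihydroxybenzophenone | O=C(c1ccccc1)c1c(O)cc(O)cc1O | starting material
2 | (2,6-dihydroxy-4-(methoxymethoxy)phenyl)(phenyl)methanone | COCOc1cc(O)c(C(=O)c2ccccc2)c(O)c1 | intermediate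
3 | (2,6-dihydroxy-3-iodo-4-(methoxymethoxy)phenyl)(phenyl)methanone | COCOc1cc(O)c(C(=O)c2ccccc2)c(O)c1I | intermediate
4 | 1-phenylvinylboronic acid pinacol ester | C=C(c1ccccc1)B1OC(C)(C)C(C)(C)O1 | starting material
5 | (2,6-dihydroxy-4-(methoxymethoxy)-3-(1-phenylvinyl)phenyl)(phenyl)methanone | C=C(c1ccccc1)c1c(O)c(C(=O)c2ccccc2)c(O)cc1OCOC | intermediate
6 | carbon monoxide | [C-]#[O+] | starting material
7 | (R)-8-benzoyl-7-hydroxy-5-(methoxymethoxy)-4-phenylchroman-2-one | COCOc1cc(O)c(C(=O)c2ccccc2)c2c1[C@@H](c1ccccc1)CC(=O)O2 | intermediate
8 | (R)-8-benzoyl-5,7-dihydroxy-4-phenylchroman-2-one | Oc1cc(O)c(C(=O)c2ccccc2)c2c1[C@@H](c1ccccc1)CC(=O)O2 | intermediate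
9 | 3-chloro-3-methylbut-1-yne | C#CC(C)(C)Cl | starting material
10 | (R)-8-benzoyl-7-hydroxy-5-((2-methylbut-3-yn-2-yl)oxy)-4-phenylchroman-2-one | C#CC(C)(C)Oc1cc(O)c(C(=O)c2ccccc2)c2c1[C@@H](c1ccccc1)CC(=O)O2 | intermediate
11 | (R)-8-benzoyl-7-hydroxy-5-((2-methylbut-3-en-2-yl)oxy)-4-phenylchroman-2-one | C=CC(C)(C)Oc1cc(O)c(C(=O)c2ccccc2)c2c1[C@@H](c1ccccc1)CC(=O)O2 | intermediate
12 | (4R)-8-benzoyl-7-hydroxy-6-(3-methylbut-2-en-1-yl)-4-phenyl-3,4-dihydro-2H-chromene-2,5(6H)-dione, C6 epimers, not isolated | O=C1C(CC=C(C)C)C(O)=C(C(=O)c2ccccc2)C2=C1[C@@H](c1ccccc1)CC(=O)O2 | intermediate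
13 | (R)-8-benzoyl-5,7-dihydroxy-6-(3-methylbut-2-en-1-yl)-4-phenylchroman-2-one | CC(C)=CCc1c(O)c(C(=O)c2ccccc2)c2c(c1O)[C@@H](c1ccccc1)CC(=O)O2 | target

Total step count: 8
Longest linear sequence: 8 steps (1 to 13)

Steps most likely to fail

Step 4. Hydropalladation of the doubly ortho-flanked, twisted alkene may be slow or reversible, which would give low conversion or poor facial selectivity. Loss of the acetal under the reaction conditions would also open the second lactonisation mode. The fallback sets out from 2 and returns at 7. Ortho-formylation of 2 (MgCl2, Et3N, paraformaldehyde, MeCN, reflux) should give 3-benzoyl-2,4-dihydroxy-6-(methoxymethoxy)benzaldehyde F1, again as one isomer because the two CH positions of 2 are equivalent. Wittig reaction with ethyl (triphenylphosphoranylidene)acetate in N,N-diethylaniline at reflux should pass through ethyl 3-(3-benzoyl-2,4-dihydroxy-6-(methoxymethoxy)phenyl)acrylate F2 (not isolated). This ester lactonises onto the only free hydroxyl beside the side chain to give 8-benzoyl-7-hydroxy-5-(methoxymethoxy)-2H-chromen-2-one F3. Rhodium-catalysed asymmetric 1,4-addition of phenylboronic acid (Rh(acac)(C2H4)2, the SEGPHOS antipode that gives R, dioxane/H2O, 60 °C) should then deliver 7.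

Step 3. Transmetalation at the hindered iodophenoxide may be slow, so that protodeiodination or protodeboronation of the vinyl boronate takes over. The fallback sets out from 3 and returns at 5. Palladium-catalysed coupling of 3 with commercial acetophenone N-tosylhydrazone (Pd2(dba)3, XPhos, excess LiOt-Bu, dioxane, 90 °C) proceeds through a palladium carbene, aryl migration and β-hydride elimination, and should give the 1,1-diarylethene 5 directly without an organoboron partner.

Step 6. Etherification with the tertiary electrophile at the hindered 5-OH may be incomplete, or may run on to double O-alkylation. The fallback sets out from 8 and returns at 11, and also removes the semi-hydrogenation. tert-Butyl (2-methylbut-3-en-2-yl) carbonate F4 would be prepared from 2-methylbut-3-en-2-ol, n-BuLi and Boc2O. Palladium-catalysed decarboxylative allylic etherification of 8 with F4 (Pd(PPh3)4, THF, 0 °C) should give the tertiary 1,1-dimethylallyl ether 11 by phenoxide attack at the more substituted allyl terminus.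

Further compounds
F1 | step 4 | 3-benzoyl-2,4-dihydroxy-6-(methoxymethoxy)benzaldehyde | O=Cc1c(O)c(C(=O)c2ccccc2)c(O)cc1OCOC
F2 | step 4 | ethyl 3-(3-benzoyl-2,4-dihydroxy-6-(methoxymethoxy)phenyl)acrylate (not isolated) | CCOC(=O)C=Cc1c(O)c(C(=O)c2ccccc2)c(O)cc1OCOC
F3 | step 4 | 8-benzoyl-7-hydroxy-5-(methoxymethoxy)-2H-chromen-2-one | COCOc1cc(O)c(C(=O)c2ccccc2)c2oc(=O)ccc12
F0 | step 3 | none | none
F4 | step 6 | tert-butyl (2-methylbut-3-en-2-yl) carbonate | C=CC(C)(C)OC(=O)OC(C)(C)C
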